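**Strategy.** The route rests on disconnecting rings B and C together: the benzenoid ring B (C3a–C7a) and the fused five-membered lactone ring C arise from one thermal hexadehydro-Diels–Alder reaction of an acetal-ester-tethered triyne, whose 4,5-aryne is captured by methanol. The step exploits the fusion of lactone ring C to ring B next to an unsubstituted C4 and a methoxylated C5: ring strain steers the methanol oxygen to C5 and the proton to C4. The precursor is a silylated propiolate ester of an α-ethoxy diynyl carbinol, its silicon becoming the C7 phenol and its silyl ether the C6 benzylic alcohol; the C3 configuration is set at the end by lipase dynamic resolution.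

Key step: step 5

Remark on numbering: positions follow isobenzofuran-1(3H)-one (C1 carbonyl, O2, C3 acetal or lactol carbon, C3a, C4–C7, C7a); ring B is its benzene ring, ring C the lactone, ring A the benzoate ring.

Remark on the stereocentre: C3 of a 3-hydroxyphthalide can epimerise through the ring-opened formyl acid, so the (3R)-lactol is assumed to be the kinetically released product and is set free only in the last step, under neutral, non-aqueous, cold conditions.

Remark on materials: tert-butyldimethyl(prop-2-yn-1-yloxy)silane is taken as purchased.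

Step 1
Reactants: 1 tert-butyldimethyl(prop-2-yn-1-yloxy)silane
Product: 2 (3-bromoprop-2-yn-1-yloxy)(tert-butyl)dimethylsilane
Conditions: NBS (1.1 equiv), AgNO3 (10 mol %), acetone, rt, dark
Reagents that add atoms: N-bromosuccinimide, O=C1CCC(=O)N1Br
Why: Silver-catalysed electrophilic bromination of a terminal alkyne through its silver acetylide is reliable and does not touch the silyl ether.

Step 2
Reactants: 2 (3-bromoprop-2-yn-1-yloxy)(tert-butyl)dimethylsilane; 3 3,3-diethoxyprop-1-yne
Product: 4 tert-butyl[(6,6-diethoxyhexa-2,4-diyn-1-yl)oxy]dimethylsilane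
Conditions: CuCl (5 mol %), NH2OH·HCl (0.3 equiv), n-BuNH2 (30% aq.), Et2O, 0 °C, slow addition of 2
Reagents that add atoms: none
Why: Cadiot–Chodkiewicz coupling, in which the copper acetylide of 3 (hydroxylamine keeping copper monovalent) couples with the bromoalkyne to give the unsymmetrical 1,3-diyne, the acetal and the silyl ether both being stable to aqueous amine.

Step 3
Reactants: 5 propiolic acid
Product: 7 3-(diethylsilyl)propiolic acid, via diethylsilyl 3-(diethylsilyl)propiolate 6 (not isolated)
Conditions: LDA (2.1 equiv), THF, −78 °C; Et2SiHCl (2.2 equiv), −78 → 0 °C; aq. citric acid work-up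
Reagents that add atoms: chlorodiethylsilane, CC[SiH](Cl)CC
Why: Double deprotonation gives the lithium acetylide carboxylate, which is silylated on carbon and oxygen by substitution at Si–Cl (the Si–H bond is inert to the acetylide in the cold), and the labile silyl ester is hydrolysed on mildly acidic work-up while C(sp)–Si and Si–H survive.

Step 4
Reactants: 4 tert-butyl[(6,6-diethoxyhexa-2,4-diyn-1-yl)oxy]dimethylsilane; 7 3-(diethylsilyl)propiolic acid
Product: 9 6-(tert-butyldimethylsilyloxy)-1-ethoxyhexa-2,4-diyn-1-yl 3-(diethylsilyl)propiolate (racemic), via α-chloro ether 8 (not isolated)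
Conditions: AcCl (3 equiv), SOCl2 (2 mol %), CH2Cl2, 0 °C → rt, then evaporate; 7 (1.1 equiv), i-Pr2NEt (1.2 equiv), CH2Cl2, −20 → 0 °C
Reagents that add atoms: acetyl chloride, CC(=O)Cl (its chlorine sits in 8 only and is lost on the way to 9)
Why: Acetal–acyl chloride exchange gives the α-chloro ether with loss of ethyl acetate, and the carboxylate of 7 then displaces chloride through the alkynyl-stabilised oxocarbenium ion, the same O-alkylation that makes alkoxymethyl esters, which forms the acetal carbon as a racemate; excess acetyl chloride is removed first so that 7 is not turned into a mixed anhydride.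

Step 5
Reactants: 9 6-(tert-butyldimethylsilyloxy)-1-ethoxyhexa-2,4-diyn-1-yl 3-(diethylsilyl)propiolate (racemic); 10 methanol
Product: 12 6-[(tert-butyldimethylsilyloxy)methyl]-7-(diethylsilyl)-3-ethoxy-5-methoxyisobenzofuran-1(3H)-one (racemic), via 4,5-aryne 11 (not isolated)
Conditions: MeOH/benzene (1:1, 0.01 M in 9, degassed), 2,6-di-tert-butyl-4-methylpyridine (10 mol %), sealed tube, 100 °C
Reagents that add atoms: none
Why: Thermal hexadehydro-Diels–Alder reaction, in which the silyl ynoate (2π, C7a≡C7) adds across the termini of the tethered 1,3-diyne (4π, C3a to C6) in a unimolecular, strongly asynchronous [4+2] process that forms C3a–C7a and C6–C7 and leaves a 4,5-didehydroarene. Ring B closes as the six-membered [4+2] ring, and lactone ring C closes in the same event because the three-atom O–C(=O) tether links the two carbons that form the C3a–C7a bond (the five-membered ring fusion of an intramolecular cycloaddition); no stereocentre is created and C3 stays racemic. The closest known reactions are the cycloisomerisations of diynyl-carbinol propiolate esters to phthalide-fused arynes and their capture by alcohols. The fused five-membered ring compresses the internal angle at C4 and opens that at C5, so C5 is the more electrophilic aryne carbon and methanol, acting through a hydrogen-bonded dimer, delivers oxygen to C5 and the proton to C4. The selectivities needed are this regiochemistry and O–H addition over hydrogen transfer from the carbinol C–H; the first is secured by ring-fusion distortion, the second by the high methanol concentration, while high dilution of 9 suppresses intermolecular aryne reactions and the hindered pyridine scavenges acid that would cleave the acyloxy acetal. The C7 silicon and the C6 silyloxymethyl group are spectators, since the CH2O oxygen cannot reach C5 in a ring of reasonable size.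

Step 6
Reactants: 12 6-[(tert-butyldimethylsilyloxy)methyl]-7-(diethylsilyl)-3-ethoxy-5-methoxyisobenzofuran-1(3H)-one (racemic)
Product: 14 3-ethoxy-7-hydroxy-6-(hydroxymethyl)-5-methoxyisobenzofuran-1(3H)-one (racemic), via benzoxasilole 13 (not isolated)
Conditions: TBAF (2.5 equiv), THF, 0 °C → rt; then KHCO3 (3 equiv), 30% aq. H2O2 (10 equiv), EtOH, rt
Reagents that add atoms: hydrogen peroxide, OO
Why: Fluoride removes the silyl ether and promotes dehydrogenative Si–O coupling of the freed C6 alkoxide with the neighbouring Si–H to a five-membered benzoxasilole, whose Si–O bond makes silicon oxidisable, and Tamao–Fleming oxidation with buffered peroxide then moves the aryl group from silicon to oxygen at C7 and hydrolysis frees the phenol and the benzylic alcohol; ethanol as co-solvent makes any alkoxy exchange at C3 degenerate.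

Step 7
Reactants: 15 methyl 2,4-dihydroxy-3,6-dimethylbenzoate
Product: 16 methyl 2-hydroxy-4-methoxy-3,6-dimethylbenzoate
Conditions: MeI (1.2 equiv), K2CO3 (1.5 equiv), acetone, reflux
Reagents that add atoms: iodomethane, CI
Why: Williamson O-methylation is selective for the 4-hydroxyl because the 2-hydroxyl is hydrogen-bonded to the ester carbonyl and flanked by a methyl group.

Step 8
Reactants: 16 methyl 2-hydroxy-4-methoxy-3,6-dimethylbenzoate
Product: 17 2-hydroxy-4-methoxy-3,6-dimethylbenzoic acid (ring A acid)
Conditions: KOH (6 equiv), DMSO/H2O (4:1), 90 °C; then 1 M HCl to pH 2 at 0 °C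
Reagents that add atoms: potassium hydroxide, [K+].[OH-] (one carboxyl oxygen)
Why: Saponification of the hindered di-ortho-substituted ester needs poorly solvated hydroxide in aqueous DMSO, and cold acidification avoids decarboxylation of the electron-rich salicylic acid.

Step 9
Reactants: 14 3-ethoxy-7-hydroxy-6-(hydroxymethyl)-5-methoxyisobenzofuran-1(3H)-one (racemic); 17 2-hydroxy-4-methoxy-3,6-dimethylbenzoic acid
Product: 18 (3-ethoxy-7-hydroxy-5-methoxy-1-oxo-1,3-dihydroisobenzofuran-6-yl)methyl 2-hydroxy-4-methoxy-3,6-dimethylbenzoate (racemic)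
Conditions: PPh3 (1.3 equiv), DIAD (1.3 equiv, added last), THF, 0 °C → rt
Reagents that add atoms: none
Why: Mitsunobu esterification, in which the carboxylic acid (by far the most acidic O–H present) protonates the betaine and its carboxylate displaces the benzylic oxyphosphonium ion, so the hindered acid is joined by alkyl–oxygen bond formation instead of acylation, and an ortho-quinone methide formed from the activated salicyl alcohol would be captured by the same carboxylate to give the same ester.

Step 10
Reactants: 18 (3-ethoxy-7-hydroxy-5-methoxy-1-oxo-1,3-dihydroisobenzofuran-6-yl)methyl 2-hydroxy-4-methoxy-3,6-dimethylbenzoate (racemic)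
Product: 19 (3,7-dihydroxy-5-methoxy-1-oxo-1,3-dihydroisobenzofuran-6-yl)methyl 2-hydroxy-4-methoxy-3,6-dimethylbenzoate (racemic lactol)
Conditions: 0.5 M aq. HCl/THF (1:4), 40 °C
Reagents that add atoms: water, O
Why: Acid-catalysed hydrolysis of the cyclic acyl acetal through the phthalidyl oxocarbenium ion gives the lactol as a racemate, and dilute acid is used because the benzylic ester flanked by OMe and OH would ionise in strong acid.

Step 11
Reactants: 19 (3,7-dihydroxy-5-methoxy-1-oxo-1,3-dihydroisobenzofuran-6-yl)methyl 2-hydroxy-4-methoxy-3,6-dimethylbenzoate (racemic lactol)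
Product: 20 [(3R)-3-acetoxy-7-hydroxy-5-methoxy-1-oxo-1,3-dihydroisobenzofuran-6-yl]methyl 2-hydroxy-4-methoxy-3,6-dimethylbenzoate
Conditions: immobilised Burkholderia cepacia lipase (chosen by screening for (R)-selective acylation), vinyl acetate (5 equiv), Et3N (5 mol %), toluene, 40 °C
Reagents that add atoms: vinyl acetate, C=COC(C)=O
Why: Lipase-catalysed dynamic kinetic resolution, in which the lactol enantiomers interconvert through the ring-opened formyl acid while the enzyme irreversibly acetylates only the (R)-lactol with the enol ester, so the active site sets C3 and the hindered, hydrogen-bonded phenols stay free.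

Step 12
Reactants: 20 [(3R)-3-acetoxy-7-hydroxy-5-methoxy-1-oxo-1,3-dihydroisobenzofuran-6-yl]methyl 2-hydroxy-4-methoxy-3,6-dimethylbenzoate
Product: 21 [(3R)-3,7-dihydroxy-5-methoxy-1-oxo-1,3-dihydroisobenzofuran-6-yl]methyl 2-hydroxy-4-methoxy-3,6-dimethylbenzoate (CNP0398000.1)
Conditions: immobilised Burkholderia cepacia lipase, n-BuOH (5 equiv), MTBE, 0–5 °C; filter, evaporate cold
Reagents that add atoms: none
Why: Lipase-catalysed alcoholysis cleaves the acyl–oxygen bond of the acetate, so the C3–O bond and the (R) configuration are retained, the same enzyme prefers the (R)-acetate, and base-free, cold, non-aqueous conditions keep ring–chain racemisation of the lactol slow.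

**Compound list**

1 | tert-butyldimethyl(prop-2-yn-1-yloxy)silane | C#CCO[Si](C)(C)C(C)(C)C | starting material
2 | (3-bromoprop-2-yn-1-yloxy)(tert-butyl)dimethylsilane | BrC#CCO[Si](C)(C)C(C)(C)C | intermediate
3 | 3,3-diethoxyprop-1-yne | CCOC(OCC)C#C | starting material
4 | tert-butyl[(6,6-diethoxyhexa-2,4-diyn-1-yl)oxy]dimethylsilane | CCOC(OCC)C#CC#CCO[Si](C)(C)C(C)(C)C | intermediate
5 | propiolic acid | C#CC(=O)O | starting material
6 | diethylsilyl 3-(diethylsilyl)propiolate (not isolated) | CC[SiH](CC)C#CC(=O)O[SiH](CC)CC | intermediate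
7 | 3-(diethylsilyl)propiolic acid | CC[SiH](CC)C#CC(=O)O | intermediate
8 | tert-butyl[(6-chloro-6-ethoxyhexa-2,4-diyn-1-yl)oxy]dimethylsilane (racemic α-chloro ether, not isolated) | CCOC(Cl)C#CC#CCO[Si](C)(C)C(C)(C)C | intermediate
9 | 6-(tert-butyldimethylsilyloxy)-1-ethoxyhexa-2,4-diyn-1-yl 3-(diethylsilyl)propiolate (racemic) | CCOC(OC(=O)C#C[SiH](CC)CC)C#CC#CCO[Si](C)(C)C(C)(C)C | intermediate
10 | methanol | CO | starting material
11 | 6-[(tert-butyldimethylsilyloxy)methyl]-7-(diethylsilyl)-3-ethoxy-4,5-didehydroisobenzofuran-1(3H)-one (racemic aryne, not isolated) | CCOC1OC(=O)C2=C1C#CC(CO[Si](C)(C)C(C)(C)C)=C2[SiH](CC)CC | intermediate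
12 | 6-[(tert-butyldimethylsilyloxy)methyl]-7-(diethylsilyl)-3-ethoxy-5-methoxyisobenzofuran-1(3H)-one (racemic) | CCOC1OC(=O)c2c1cc(OC)c(CO[Si](C)(C)C(C)(C)C)c2[SiH](CC)CC | intermediate
13 | tricyclic 1,1-diethyl-1,3-dihydro-2,1-benzoxasilole (Si on C7, O–CH2 on C6) fused to the 3-ethoxy-5-methoxyphthalide (racemic, not isolated) | CCOC1OC(=O)c2c1cc(OC)c1c2[Si](CC)(CC)OC1 | intermediate
14 | 3-ethoxy-7-hydroxy-6-(hydroxymethyl)-5-methoxyisobenzofuran-1(3H)-one (racemic) | CCOC1OC(=O)c2c(O)c(CO)c(OC)cc21 | intermediate
15 | methyl 2,4-dihydroxy-3,6-dimethylbenzoate | COC(=O)c1c(C)cc(O)c(C)c1O | starting material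
16 | methyl 2-hydroxy-4-methoxy-3,6-dimethylbenzoate | COC(=O)c1c(C)cc(OC)c(C)c1O | intermediate
17 | 2-hydroxy-4-methoxy-3,6-dimethylbenzoic acid | COc1cc(C)c(C(=O)O)c(O)c1C | intermediate
18 | (3-ethoxy-7-hydroxy-5-methoxy-1-oxo-1,3-dihydroisobenzofuran-6-yl)methyl 2-hydroxy-4-methoxy-3,6-dimethylbenzoate (racemic) | COc1cc(C)c(C(=O)OCc2c(OC)cc3c(c2O)C(=O)OC3OCC)c(O)c1C | intermediate
19 | (3,7-dihydroxy-5-methoxy-1-oxo-1,3-dihydroisobenzofuran-6-yl)methyl 2-hydroxy-4-methoxy-3,6-dimethylbenzoate (racemic) | COc1cc(C)c(C(=O)OCc2c(OC)cc3c(c2O)C(=O)OC3O)c(O)c1C | intermediate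
20 | [(3R)-3-acetoxy-7-hydroxy-5-methoxy-1-oxo-1,3-dihydroisobenzofuran-6-yl]methyl 2-hydroxy-4-methoxy-3,6-dimethylbenzoate | COc1cc(C)c(C(=O)OCc2c(OC)cc3c(c2O)C(=O)O[C@H]3OC(C)=O)c(O)c1C | intermediate
21 | [(3R)-3,7-dihydroxy-5-methoxy-1-oxo-1,3-dihydroisobenzofuran-6-yl]methyl 2-hydroxy-4-methoxy-3,6-dimethylbenzoate | COc1cc(C)c(C(=O)OCc2c(OC)cc3c(c2O)C(=O)O[C@H]3O)c(O)c1C | target

**Step count and risk**

Total step count: 12. Longest linear sequence: 9 steps (steps 1, 2, 4, 5, 6, 9, 10, 11, 12, from compound 1).

Most likely to fail, first: step 5. Methanolysis of the acyloxy acetal tether, or transesterification of the activated ynoate, may outrun the unimolecular cyclisation, and the aryne may be reduced by hydrogen transfer instead of adding methanol. The fallback sets out from 9 and takes methanol out of the cycloaddition. Heating 9 in benzene with acetic acid (10 equiv) should trap the same aryne 11 at C5 as the aryl acetate 5-acetoxy-6-[(tert-butyldimethylsilyloxy)methyl]-7-(diethylsilyl)-3-ethoxyisobenzofuran-1(3H)-one F1. Lipase-mediated butanolysis (Candida antarctica lipase B, n-BuOH, MTBE) should then release, under neutral conditions, the phenol 6-[(tert-butyldimethylsilyloxy)methyl]-7-(diethylsilyl)-3-ethoxy-5-hydroxyisobenzofuran-1(3H)-one F2. O-Methylation (MeI, K2CO3, acetone) comes back to the route at 12.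

Second: step 4. The silyl ether may be lost, the diyne may decompose under acyl chloride and traces of HCl, or the alkynyl acetal may ionise too slowly. The fallback sets out from 4 and replaces the halo ether by a pyridinium-type electrophile. TESOTf with 2,4,6-collidine (CH2Cl2, 0 °C), a combination that activates aldehyde acetals and leaves silyl ethers alone, should give the collidinium salt 1-[6-(tert-butyldimethylsilyloxy)-1-ethoxyhexa-2,4-diyn-1-yl]-2,4,6-trimethylpyridinium triflate F3. Addition of 7 with i-Pr2NEt should displace collidine from the acetal carbon and come back to the route at 9.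

Third: step 11. The enzyme may discriminate poorly between the lactol enantiomers, may prefer the (S)-lactol, or may acylate faster than the lactol racemises, which would turn the process into a plain kinetic resolution. The fallback sets out from 19 and uses a small-molecule acyl-transfer catalyst whose enantiomer can be chosen. Acylative dynamic kinetic resolution with chiral benzotetramisole, isobutyric anhydride and i-Pr2NEt in CHCl3 should give the isobutyrate [(3R)-7-hydroxy-5-methoxy-3-(2-methylpropanoyloxy)-1-oxo-1,3-dihydroisobenzofuran-6-yl]methyl 2-hydroxy-4-methoxy-3,6-dimethylbenzoate F4. Lipase butanolysis under the conditions of step 12 comes back to the route at 21.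

Further compounds
F1 | step 5 | 5-acetoxy-6-[(tert-butyldimethylsilyloxy)methyl]-7-(diethylsilyl)-3-ethoxyisobenzofuran-1(3H)-one (racemic) | CCOC1OC(=O)c2c1cc(OC(C)=O)c(CO[Si](C)(C)C(C)(C)C)c2[SiH](CC)CC
F2 | step 5 | 6-[(tert-butyldimethylsilyloxy)methyl]-7-(diethylsilyl)-3-ethoxy-5-hydroxyisobenzofuran-1(3H)-one (racemic) | CCOC1OC(=O)c2c1cc(O)c(CO[Si](C)(C)C(C)(C)C)c2[SiH](CC)CC
F3 | step 4 | 1-[6-(tert-butyldimethylsilyloxy)-1-ethoxyhexa-2,4-diyn-1-yl]-2,4,6-trimethylpyridinium triflate (racemic) | CCOC(C#CC#CCO[Si](C)(C)C(C)(C)C)[n+]1c(C)cc(C)cc1C.[O-]S(=O)(=O)C(F)(F)F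
F4 | step 11 | [(3R)-7-hydroxy-5-methoxy-3-(2-methylpropanoyloxy)-1-oxo-1,3-dihydroisobenzofuran-6-yl]methyl 2-hydroxy-4-methoxy-3,6-dimethylbenzoate | COc1cc(C)c(C(=O)OCc2c(OC)cc3c(c2O)C(=O)O[C@H]3OC(=O)C(C)C)c(O)c1C
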